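## Structural features

The target is an achiral ester built on one benzene ring. C1 of the ring carries a saturated three-carbon chain whose terminal oxygen is acylated by stearic (octadecanoic) acid; C3 and C4 carry free hydroxyls, C5 a methoxy group, and C2 and C6 are C–H. There is no second ring and no stereocentre, so no stereochemical relationship has to be set. The arene is a 3-O-methylpyrogallol unit, in which three neighbouring oxygen substituents must be told apart, two free and one methylated. The fragile parts are the electron-rich catechol, which air oxidises to an ortho-quinone once base or traces of copper or iron are present, and the primary alkyl ester, which rules out hydroxide, alkoxide and hydride reagents late in the route. The carbon skeleton is trivial; the difficulty is to place the third oxygen at C3 and nowhere else, and to acylate the aliphatic hydroxyl without touching a phenol. The feature used is that C3 is the only unsubstituted carbon ortho to the C4 hydroxyl: the other ortho carbon, C5, holds the methoxy group and the para carbon, C1, holds the chain. The target is therefore the ortho-hydroxylation product of a 4-alkyl-2-methoxyphenol, and the C3–O bond can be made last, by a phenol-directed C–H oxygenation on the complete ester.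

## Logic of the disconnections

5 back to 4: no skeletal bond is cut; only the two O–H bonds of the catechol are removed, which leads to the ortho-quinone oxidation level. The reason is that this is the level an aerobic ortho-oxygenation of a phenol delivers, and that the air-sensitive catechol is best formed last. Nothing is gained in skeleton, but the most fragile function is kept out of all earlier operations. The forward step must be a mild, near-neutral two-electron reduction that spares the ester, adds nothing to the ring, and is run without copper and without air.

4 back to 3: the C3–O bond is cut and replaced by C3–H, and the C4 carbonyl reverts to the phenolic hydroxyl. The cut is made here because C3 is the single free ortho position of that phenol. The trioxygenated arene is thereby reduced to a guaiacol-type phenol whose substitution pattern is that of a purchasable phenylpropanoid, and no protecting group is needed. The forward step must oxygenate the ortho C–H bond and not the methoxy-bearing carbon, must avoid radical coupling of the phenol and addition of unreacted phenol to the quinone, and must leave the remote ester alone. The precursor 3 is kept with its phenol free, because that hydroxyl is the handle by which copper holds the substrate.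

3 back to 1 and 2: the acyl C–O bond of the ester is cut. This gives two commercial compounds that together contain every carbon of the target. The forward step must acylate the primary aliphatic hydroxyl of 1 while its phenol stays free. An enzyme that accepts only aliphatic alcohols as acyl acceptors meets this in one step and is preferred here to acid catalysis, where selectivity rests on rate alone.

## Other disconnections considered

Alternative 1: The cut runs through the arene: ring bonds C2–C3, C4–C5 and C5–C6 are opened, so that the benzene ring is assembled from the four-carbon cyclobutenone A1, 3-(3-oxocyclobut-1-en-1-yl)propyl stearate, and the two-carbon alkyne A2, di-tert-butoxyethyne. Forward, light and then mild warming would open A1 to a vinylketene, which would add A2 across its ketene C=C bond. The new four-membered ring would open again, and the dienylketene would close by a six-electron electrocyclisation and enolise to the phenol A3, 3-(3,4-di-tert-butoxy-5-hydroxyphenyl)propyl stearate (a Danheiser benzannulation). In its favour, the three ring oxygens are formed already differentiated: the one free hydroxyl of A3 sits at C5, where the methyl group belongs. O-Methylation and acid cleavage of the two tert-butyl ethers would then finish the target with no regiochemical question and no oxidation at a phenol. On certainty of the oxygenation pattern, and on the gentleness of the final unmasking of the catechol, this plan is the better one. Against it, A1 is not commercial and needs its own ketene–alkyne cycloaddition and dehalogenation. A2 is heat-sensitive, and its tert-butyl groups, like those of A3, can be lost at the temperatures of the cascade. Two steps still follow the key step. Structurally it constructs a benzene ring that can be bought with its chain attached (1). Mechanistically a regiospecific pericyclic cascade stands against a catalyst-controlled C–H oxygenation. In step economy about seven or eight steps stand against three.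

Alternative 2: The cut is the bond between the benzylic carbon and the middle carbon of the chain, taken as a C=C bond. Forward, the silyl-protected styrene A4, 1,2-bis[(tert-butyldimethylsilyl)oxy]-5-ethenyl-3-methoxybenzene, and allyl stearate A5 would be joined by the second-generation Grubbs catalyst RuCl2(PCy3)(H2IMes)(CHPh). The usual cycloaddition and cycloreversion sequence at the ruthenium carbene would give the cinnamyl ester A6, (E)-3-{3,4-bis[(tert-butyldimethylsilyl)oxy]-5-methoxyphenyl}prop-2-en-1-yl stearate. In its favour, cross-metathesis of styrenes with allylic esters is established and tolerates esters and silyl ethers. The alkene geometry does not matter because the double bond is hydrogenated afterwards, and all three oxygens are in place from the start. On functional-group tolerance and on freedom from oxidation chemistry at the ring, the alternative is at least the equal of the chosen plan. Against it, A4 must first be made from a trioxygenated benzaldehyde by silylation and methylenation, and self-metathesis of both partners wastes material. Hydrogenation of A6, an allylic and benzylic ester, can cleave the C–O bond and lose the acid 2. Fluoride desilylation next to a fatty ester risks acyl migration to the freed phenoxides. Structurally the plan builds a C–C bond of a chain that 1 already contains. Mechanistically it relies on a dependable olefination–reduction pair that solves no problem of the target. In step economy about six steps (two to A4, one to A5, metathesis, hydrogenation, desilylation) stand against three.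

Alternative 3: The cut is the bond between C1 of the arene and the benzylic carbon. Forward, the aryl bromide A7, 1,2-bis(benzyloxy)-5-bromo-3-methoxybenzene, and the alkyl bromide A8, 3-bromopropyl stearate, would be coupled with NiI2, 4,4'-di-tert-butyl-2,2'-bipyridine and Zn in a cross-electrophile coupling. This involves oxidative addition of A7 to zerovalent nickel, capture of the alkyl radical from A8 and reductive elimination, and would give A9, 3-[3,4-bis(benzyloxy)-5-methoxyphenyl]propyl stearate. Hydrogenolysis of the two benzyl ethers over Pd/C would then release the target. In its favour, the plan is convergent, esters are tolerated, and no organometallic reagent has to be prepared. Only one neutral, non-oxidative step follows the key step. In the handling of the sensitive catechol, which is unmasked last without passing through a quinone, this plan is better than the chosen one. Against it, the bromine of A7 is meta to both flanking oxygens, a position that electrophilic bromination of a 1,2,3-trioxygenated benzene does not reach, so A7 needs several steps. Its electron-rich C–Br bond should add slowly to nickel, which favours dimerisation and reduction of A8, and A8 itself costs a step. Structurally it forms a C–C bond that 1 already has. Mechanistically the selectivity problem moves from the site of oxygenation to cross- versus homo-coupling. In step economy about six or seven steps stand against three.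

Key step: step 2

Remark on the chemistry: the target has no stereocentre, and 1 is treated as a purchasable phenylpropanoid, so the route needs no stereocontrol and begins with the ester formation.

## Route

Step 1  
Reactants: 1, dihydroconiferyl alcohol, 3-(4-hydroxy-3-methoxyphenyl)propan-1-ol; 2, stearic acid (octadecanoic acid)  
Product: 3, 3-(4-hydroxy-3-methoxyphenyl)propyl stearate  
Conditions: Novozym 435 (immobilised Candida antarctica lipase B), 4 Å MS, 2-methylbutan-2-ol, 60 °C  
Reagents that add atoms: none  
Why: Lipase-catalysed esterification: the acyl-enzyme formed from 2 at the active-site serine is taken over by the unhindered primary alcohol of 1, while the phenolic hydroxyl is not acylated by this enzyme, so 3 should form without a protecting group; the sieves bind the water and pull the equilibrium to the ester.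

Step 2  
Reactants: 3, 3-(4-hydroxy-3-methoxyphenyl)propyl stearate  
Product: 4, the ortho-quinone 3-(5-methoxy-3,4-dioxocyclohexa-1,5-dien-1-yl)propyl stearate  
Conditions: Cu(CH3CN)4PF6 (8 mol%), N,N'-di-tert-butylethylenediamine (15 mol%), O2 (1 atm), 4 Å MS, CH2Cl2, 23 °C; 10% aq NaHSO4 wash, crude 4 taken on at once  
Reagents that add atoms: dioxygen, O=O  
Why: Monovalent copper, the diamine and O2 should assemble a side-on peroxo-bridged dicopper complex of divalent copper, to which 3 binds as its phenolate after deprotonation by the diamine. The bound peroxide then attacks the ortho carbon C3 in an inner-sphere electrophilic aromatic substitution, which makes the new C3–O bond; the copper catecholate so formed is oxidised further and leaves as quinone 4, with water as the only co-product. The closest known reaction type is the tyrosinase-like catalytic aerobic ortho-oxygenation of 4-alkyl- and 2,4-disubstituted phenols to ortho-quinones with this copper–diamine pair, here transferred to a guaiacol that carries a fatty ester chain. No ring is closed and no stereocentre is created. The selectivity needed is oxygenation of the C3–H bond in preference to attack at the methoxy-bearing C5, to radical C–C or C–O coupling of the phenol, and to addition of unreacted 3 to the quinone. The substrate should secure it: C3 is the single free ortho position, the para position is blocked by the chain, oxygen is passed on within the copper–phenolate complex and not by a free radical, and in 4 the unsubstituted β-carbon C6 is flanked by two substituted carbons and made electron-rich by the neighbouring methoxy group. The stearate neither binds copper nor is oxidised. The acidic wash takes out copper and the basic diamine, which stops base-induced tautomerisation of 4 to a quinone methide before step 3.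

Step 3  
Reactants: 4, 3-(5-methoxy-3,4-dioxocyclohexa-1,5-dien-1-yl)propyl stearate  
Product: 5, the target 3-(3,4-dihydroxy-5-methoxyphenyl)propyl stearate  
Conditions: Na2S2O4, THF–H2O (degassed), Ar, 23 °C  
Reagents that add atoms: none  
Why: Dithionite reduction of an ortho-quinone: two electrons and two protons are delivered to the dione, which aromatises to the catechol; the alkyl ester is inert in the near-neutral aqueous medium, and since copper and amine were washed out in step 2, nothing is left to catalyse aerial re-oxidation of 5 during work-up.

## Compound list

1 | dihydroconiferyl alcohol, 3-(4-hydroxy-3-methoxyphenyl)propan-1-ol | OCCCc1ccc(O)c(OC)c1 | starting material  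
2 | stearic acid (octadecanoic acid) | CCCCCCCCCCCCCCCCCC(=O)O | starting material  
3 | 3-(4-hydroxy-3-methoxyphenyl)propyl stearate | CCCCCCCCCCCCCCCCCC(=O)OCCCc1ccc(O)c(OC)c1 | intermediate  
4 | 3-(5-methoxy-3,4-dioxocyclohexa-1,5-dien-1-yl)propyl stearate | CCCCCCCCCCCCCCCCCC(=O)OCCCC1=CC(=O)C(=O)C(OC)=C1 | intermediate  
5 | 3-(3,4-dihydroxy-5-methoxyphenyl)propyl stearate (CNP0209578.0) | CCCCCCCCCCCCCCCCCC(=O)OCCCc1cc(O)c(O)c(OC)c1 | target  

## Step count and least certain steps

Total step count: 3. Longest linear sequence: 3 (1 → 3 → 4 → 5).

Step 2 (key step). Most likely to go wrong: oxygenation may be overtaken by radical dimerisation of the electron-rich phenol or by addition of unreacted phenol to the quinone. The methoxy oxygen may also chelate copper together with the phenolate and slow oxygen transfer. While the diamine is still present, the quinone can tautomerise through its benzylic hydrogens to a quinone methide and oligomerise. Fallback, setting out from 3 and using no quinone: magnesium-mediated ortho-formylation (MgCl2, Et3N, paraformaldehyde, MeCN, reflux) would place a formyl group on the same free ortho carbon and give the salicylaldehyde 3-(3-formyl-4-hydroxy-5-methoxyphenyl)propyl stearate F1. A Dakin-type Baeyer–Villiger oxidation with mCPBA (CH2Cl2, 0 °C) would turn the formyl group into the aryl formate 3-[3-(formyloxy)-4-hydroxy-5-methoxyphenyl]propyl stearate F2. Brief methanolysis of this formate (Et3N, degassed MeOH, 0 °C), which is far faster than transesterification of the alkyl stearate, would come back to the route at 5.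

Step 3. Most likely to go wrong: hydrogensulfite formed from the reductant may add to the quinone ring in a conjugate fashion. The crude quinone may dimerise or tautomerise before it is reduced. The electron-rich catechol may be re-oxidised by air during work-up and chromatography. Fallback, setting out from 4: reductive acetylation (Zn, Ac2O, NaOAc, 23 °C) would trap the reduced ring as the diacetate 3-[3,4-bis(acetyloxy)-5-methoxyphenyl]propyl stearate F3, which is not air-sensitive and can be purified on silica. Aminolysis of the two aryl acetates with pyrrolidine (CH2Cl2, 0 °C, Ar), to which the much less electrophilic alkyl stearate should be inert, would come back at 5.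

Step 1. Most likely to go wrong: the enzymatic esterification may stall at partial conversion through build-up of water, slow turnover of the long-chain solid acid, or poor mutual solubility of the polar alcohol and the fatty acid. Fallback, setting out from 1: acylation of both hydroxyls with commercial stearoyl chloride (2.2 equiv, Et3N, cat. DMAP, CH2Cl2, 0 to 23 °C) would give the bis-ester 2-methoxy-4-[3-(stearoyloxy)propyl]phenyl stearate F4. Pyrrolidine (1.1 equiv, CH2Cl2, 0 °C) would then aminolyse the aryl ester only and come back to the route at 3.

## Further compounds

F1 | step 2 | 3-(3-formyl-4-hydroxy-5-methoxyphenyl)propyl stearate | CCCCCCCCCCCCCCCCCC(=O)OCCCc1cc(C=O)c(O)c(OC)c1  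
F2 | step 2 | 3-[3-(formyloxy)-4-hydroxy-5-methoxyphenyl]propyl stearate | CCCCCCCCCCCCCCCCCC(=O)OCCCc1cc(OC=O)c(O)c(OC)c1  
F3 | step 3 | 3-[3,4-bis(acetyloxy)-5-methoxyphenyl]propyl stearate | CCCCCCCCCCCCCCCCCC(=O)OCCCc1cc(OC(C)=O)c(OC(C)=O)c(OC)c1  
F4 | step 1 | 2-methoxy-4-[3-(stearoyloxy)propyl]phenyl stearate | CCCCCCCCCCCCCCCCCC(=O)OCCCc1ccc(OC(=O)CCCCCCCCCCCCCCCCC)c(OC)c1  
A1 | alternative 1 | 3-(3-oxocyclobut-1-en-1-yl)propyl stearate | CCCCCCCCCCCCCCCCCC(=O)OCCCC1=CC(=O)C1  
A2 | alternative 1 | di-tert-butoxyethyne | CC(C)(C)OC#COC(C)(C)C  
A3 | alternative 1 | 3-(3,4-di-tert-butoxy-5-hydroxyphenyl)propyl stearate | CCCCCCCCCCCCCCCCCC(=O)OCCCc1cc(O)c(OC(C)(C)C)c(OC(C)(C)C)c1  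
A4 | alternative 2 | 1,2-bis[(tert-butyldimethylsilyl)oxy]-5-ethenyl-3-methoxybenzene | C=Cc1cc(OC)c(O[Si](C)(C)C(C)(C)C)c(O[Si](C)(C)C(C)(C)C)c1  
A5 | alternative 2 | allyl stearate (prop-2-en-1-yl octadecanoate) | CCCCCCCCCCCCCCCCCC(=O)OCC=C  
A6 | alternative 2 | (E)-3-{3,4-bis[(tert-butyldimethylsilyl)oxy]-5-methoxyphenyl}prop-2-en-1-yl stearate | CCCCCCCCCCCCCCCCCC(=O)OC/C=C/c1cc(OC)c(O[Si](C)(C)C(C)(C)C)c(O[Si](C)(C)C(C)(C)C)c1  
A7 | alternative 3 | 1,2-bis(benzyloxy)-5-bromo-3-methoxybenzene | COc1cc(Br)cc(OCc2ccccc2)c1OCc1ccccc1  
A8 | alternative 3 | 3-bromopropyl stearate | CCCCCCCCCCCCCCCCCC(=O)OCCCBr  
A9 | alternative 3 | 3-[3,4-bis(benzyloxy)-5-methoxyphenyl]propyl stearate | CCCCCCCCCCCCCCCCCC(=O)OCCCc1cc(OC)c(OCc2ccccc2)c(OCc2ccccc2)c1  
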